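**Retrosynthetic overview**

1. Atom labels follow the target SMILES: octyl C1–C8; cyclobutane C9–C10–C21–C20; ring A C10–C11=C12–C13–C22–C21; ring B C13–C14(C15O2H)=C16–C17–C18–C22; ring C C18–C19–C20–C21–C22. The route rests on one feature: C18 joins C22 (the α′-carbon of a ring-A enone once C13 is a ketone) to the oxygen-bearing C17, so C22–C18 is the bond made when a C22 enol ether adds to a C18=C17 nitroalkene hanging from C20 on the concave face.
2. Ring B is made last: C13–OH and C14=C16 come from a Schenck ene shift of a C13=C14 ester; C13=C14 and C16–C17 come from a nitro-Michael/intramolecular Horner–Wadsworth–Emmons annulation of the C17 nitromethyl group with ethyl 2-(diethoxyphosphoryl)acrylate; C17–OH comes from the nitro group via the ketone (Nef, Luche, Mitsunobu inversion).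
3. Ring C (key): C22–C18 by intramolecular Mukaiyama–Michael addition of the C22 silyl dienol ether to the tethered (E)-nitroalkene.
4. Precursor: nitroalkene by Henry reaction and dehydration; C13 ketone by allylic oxidation; C20 arm by Horner–Wadsworth–Emmons olefination and convex-face conjugate reduction; cyclobutane by a chiral keteniminium [2+2] with cyclohexa-1,3-diene, which also supplies ring A.
5. Ring order: ring A (from the diene) with the cyclobutane, then ring C, then ring B.

Key step: step 10

Assumption: the keteniminium salt of the (2R,5R)-2,5-dimethylpyrrolidine amide is taken to give the cyclobutanone enantiomer drawn; should induction run the other way, the (2S,5S)-amide is used and nothing else changes.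

In the names below, exo means on the cyclobutane face turned away from the six-membered ring and endo means on the same side as that ring.

**Route**

Step 1
Reactants: 1 decanoyl chloride; 2 (2R,5R)-2,5-dimethylpyrrolidine
Product: 3 1-[(2R,5R)-2,5-dimethylpyrrolidin-1-yl]decan-1-one
Conditions: Et3N, DMAP (cat.), CH2Cl2, 0 °C → rt
Reagents that add atoms: none
Why: N-acylation of the secondary amine by the acid chloride (Schotten–Baumann type), with no stereocentre touched.

Step 2
Reactants: 3 amide; 4 cyclohexa-1,3-diene
Product: 8 8-exo-octyl-cis-bicyclo[4.2.0]oct-2-en-7-one, via keteniminium triflate 5 (not isolated), via cyclobutaniminium triflate 6 (not isolated), via endo-octyl cyclobutanone 7 (not isolated)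
Conditions: Tf2O, 2,4,6-collidine, 4 (3 equiv), CH2Cl2, −20 → 40 °C; then aq. NaHCO3, rt; then DBU (cat.), CH2Cl2, rt
Reagents that add atoms: water, O
Why: Keteniminium–olefin [2+2] cycloaddition in which the iminium carbon (C20) bonds to the diene terminus and the octyl-bearing carbon (C9) to the adjacent allylic carbon, so the cis-fused vinylcyclobutanone results after hydrolysis; the C2-symmetric pyrrolidine selects the olefin face (absolute configuration at C10 and C21), and base equilibration α to the ketone places the octyl group exo at C9.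

Step 3
Reactants: 8 exo-octyl cyclobutanone; 9 triethyl phosphonoacetate
Product: 10 ethyl 2-(8-exo-octyl-cis-bicyclo[4.2.0]oct-2-en-7-ylidene)acetate (E/Z mixture)
Conditions: NaH, THF, 0 °C → rt
Reagents that add atoms: none
Why: Horner–Wadsworth–Emmons olefination of the strain-activated cyclobutanone; the alkene geometry is of no consequence because C20 is reduced in the next step.

Step 4
Reactants: 10 alkylidene ester
Product: 11 ethyl 2-(8-exo-octyl-cis-bicyclo[4.2.0]oct-2-en-7-endo-yl)acetate
Conditions: Cu(OAc)2·H2O (5 mol%), 1,2-bis(diphenylphosphino)benzene (5 mol%), (EtO)2MeSiH, t-BuOH, toluene, rt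
Reagents that add atoms: none
Why: Copper hydride conjugate reduction spares the ring alkene, and hydride should reach C20 from the convex face because the concave face is screened by C22 and C13 of the folded six-membered ring while the exo octyl chain can turn away, which puts the acetate arm endo (cis to ring A, trans to octyl).

Step 5
Reactants: 11 saturated ester
Product: 12 ethyl 2-(7-exo-octyl-3-oxo-cis-bicyclo[4.2.0]oct-4-en-8-endo-yl)acetate
Conditions: Rh2(cap)4 (1 mol%; cap = caprolactamate), t-BuOOH (70% aq., 5 equiv), K2CO3 (0.5 equiv), CH2Cl2, rt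
Reagents that add atoms: tert-butyl hydroperoxide, CC(C)(C)OO
Why: Allylic oxidation through a tert-butylperoxy radical chain, in which abstraction at the secondary allylic C13–H should be preferred over the strained cyclobutyl bridgehead C10–H and peroxide capture at the less hindered terminus C13 gives the enone with C11=C12 left in place.

Step 6
Reactants: 12 enone ester
Product: 13 8-endo-(2-hydroxyethyl)-7-exo-octyl-cis-bicyclo[4.2.0]oct-4-en-3-ol (C13 epimers)
Conditions: iBu2AlH (5 equiv), CH2Cl2, −78 → 0 °C; aq. potassium sodium tartrate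
Reagents that add atoms: none
Why: Aluminium hydride reduction takes the ester to the primary alcohol and the enone 1,2 to the allylic alcohol, whose configuration does not matter because it is reoxidised.

Step 7
Reactants: 13 diol
Product: 14 2-(7-exo-octyl-3-oxo-cis-bicyclo[4.2.0]oct-4-en-8-endo-yl)acetaldehyde
Conditions: DMP (1,1,1-triacetoxy-1,1-dihydro-1,2-benziodoxol-3(1H)-one, 2.5 equiv), CH2Cl2, 0 °C → rt
Reagents that add atoms: none
Why: Hypervalent-iodine oxidation of both alcohols under neutral conditions restores the enone and gives the aldehyde without enolising either carbonyl.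

Step 8
Reactants: 14 keto aldehyde; 15 nitromethane
Product: 16 8-endo-(2-hydroxy-3-nitropropyl)-7-exo-octyl-cis-bicyclo[4.2.0]oct-4-en-3-one (carbinol epimers)
Conditions: MeNO2 (solvent), Et3N (0.3 equiv), 0 °C → rt
Reagents that add atoms: none
Why: Henry (nitroaldol) addition, selective because the aldehyde is far more electrophilic than the enone carbonyl and the weak amine does not enolise the ketone; the carbinol centre is removed in the next step.

Step 9
Reactants: 16 nitro alcohol
Product: 18 8-endo-[(E)-3-nitroprop-2-en-1-yl]-7-exo-octyl-cis-bicyclo[4.2.0]oct-4-en-3-one, via nitro mesylate 17 (not isolated)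
Conditions: MsCl, Et3N, CH2Cl2, −20 → 0 °C
Reagents that add atoms: none
Why: Mesylation followed by E1cB elimination of the β-nitro mesylate gives the conjugated nitroalkene, for which the E isomer is the stable geometry.

Step 10
Reactants: 18 nitroalkene enone
Product: 21 tricyclic nitro enone (ring C closed; C18 nitromethyl trans to C13 on ring C; rings A and C cis-fused), via silyl dienol ether 19 (not isolated), via silyl nitronate 20 (not isolated)
Conditions: Me3SiOTf (1.3 equiv), Et3N (1.1 equiv), CH2Cl2 (0.01 M), −78 → −20 °C; then AcOH, THF/H2O, 0 °C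
Reagents that add atoms: none
Why: Soft enolisation removes the kinetic α′-proton at C22 (the γ-proton at C10 sits on the cyclobutane bridgehead) to give the cross-conjugated 2-silyloxy diene, and the remaining silyl triflate activates the nitro group for an intramolecular Mukaiyama–Michael addition of C22 to C18; the closest known reaction types are the Lewis-acid-mediated addition of silyl enol ethers to nitroalkenes and silyl triflate/amine-promoted intramolecular Michael reactions of enones. Ring C (C22, C21, C20, C19, C18) closes in a 5-exo-trig mode. The C22 centre is fixed by the tether, since C19 hangs from C20 on the concave face and C18 can reach only that face of the enol ether, a cis A/C fusion being the only strain-free outcome. The C18 centre is set by the orientation of the (E)-nitrovinyl group in an open transition state, which should turn its CH=NO2 end to the convex side, away from ring A and the silyloxy group, so that C17 ends trans to C13 on ring C. The step needs chemoselectivity for ketone enolisation over the acidic γ-CH2 of the nitroalkene, secured by enolising at −78 °C with a silyl triflate and a tertiary amine instead of a metal amide, and exo over endo placement of the acceptor, since the endo mode would also allow a second closure from C17 to C11. The silyl nitronate is hydrolysed to the nitro compound on mild acid work-up.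

Step 11
Reactants: 21 tricyclic nitro enone; 22 ethyl 2-(diethoxyphosphoryl)acrylate
Product: 24 tetracyclic nitro dienoate (ethyl ester at C14; C13=C14; nitro at C17 as epimers), via phosphonate Michael adduct 23 (not isolated)
Conditions: Cs2CO3 (2.5 equiv), EtOH/CH2Cl2, 0 → 40 °C
Reagents that add atoms: none
Why: Nitro-Michael addition of the C17 nitronate to the vinylphosphonate forms C16–C17 and a phosphonate-stabilised C14 carbanion, which closes ring B by intramolecular Horner–Wadsworth–Emmons olefination of the C13 ketone; the ring is trans-fused to ring C because C17 and C13 are already trans, and C17 needs no control since it becomes a ketone.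

Step 12
Reactants: 24 nitro dienoate
Product: 26 tetracyclic C17 ketone (C13=C14 ester kept), via sodium nitronate 25 (not isolated)
Conditions: NaOEt, EtOH, 0 °C; then TiCl3 (aq.), NH4OAc, THF/H2O, pH about 5, 0 °C → rt
Reagents that add atoms: water, O
Why: Nef reaction in its reductive trivalent-titanium form (nitronate to imine to ketone) at buffered pH, which avoids strong acid or base so that C13=C14 stays out of conjugation with the new ketone and C18, now α to it, is not epimerised.

Step 13
Reactants: 26 β,γ-unsaturated ketone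
Product: 28 C13-hydroxy ene-keto ester (C13–OH cis to H22; C14=C16; C17=O), via C13 hydroperoxide 27 (not isolated)
Conditions: O2, tetraphenylporphyrin (cat.), visible light, CH2Cl2, −20 °C; then PPh3, 0 °C
Reagents that add atoms: dioxygen, O=O
Why: Schenck ene reaction of singlet oxygen, in which oxygen bonds to C13 and a C16 hydrogen (geminal to the ester and α to the ketone) is taken so that the double bond moves to C14=C16; attack should come on the face of C13=C14 that carries only H22, the other being covered by C21 and C18, which sets C13, and PPh3 reduces the hydroperoxide.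

Step 14
Reactants: 28 hydroxy ene-keto ester
Product: 29 C17-epi diol ester (C17–OH trans to C13–OH)
Conditions: NaBH4, CeCl3·7H2O, MeOH, −78 °C
Reagents that add atoms: none
Why: Luche 1,2-reduction, in which hydride is expected to add axially, anti to the axial C18–H, giving the pseudo-equatorial C17 alcohol, which is the C17 epimer of the target.

Step 15
Reactants: 29 C17-epi diol ester
Product: 30 C17 4-nitrobenzoate (C17–O cis to C13–OH, target configuration)
Conditions: 4-nitrobenzoic acid, PPh3, DIAD, THF, 0 °C → rt
Reagents that add atoms: 4-nitrobenzoic acid, OC(=O)c1ccc(cc1)[N+](=O)[O-]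
Why: Mitsunobu esterification inverts C17 by SN2 displacement of the activated secondary allylic alcohol, while the tertiary C13 alcohol does not react.

Step 16
Reactants: 30 4-nitrobenzoate
Product: 31 CNP0106718.3 (target acid)
Conditions: LiOH·H2O, THF/MeOH/H2O, 0 °C → rt; then 1 M HCl to pH 3–4, 0 °C
Reagents that add atoms: lithium hydroxide, [Li+].[OH-]
Why: Saponification cleaves the 4-nitrobenzoate at the acyl–oxygen bond (C17 configuration kept) and the ethyl ester, and cold, mild acidification frees the acid without ionising the tertiary allylic alcohol.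

**Compound list**

1 | decanoyl chloride | CCCCCCCCCC(=O)Cl | starting material
2 | (2R,5R)-2,5-dimethylpyrrolidine | C[C@@H]1CC[C@@H](C)N1 | starting material
3 | 1-[(2R,5R)-2,5-dimethylpyrrolidin-1-yl]decan-1-one | CCCCCCCCCC(=O)N1[C@H](C)CC[C@H]1C | intermediate
4 | cyclohexa-1,3-diene | C1=CC=CCC1 | starting material
5 | 1-(dec-1-en-1-ylidene)-(2R,5R)-2,5-dimethylpyrrolidinium triflate (keteniminium triflate) | CCCCCCCCC=C=[N+]1[C@H](C)CC[C@H]1C.[O-]S(=O)(=O)C(F)(F)F | intermediate
6 | 1-(8-octyl-cis-bicyclo[4.2.0]oct-2-en-7-ylidene)-(2R,5R)-2,5-dimethylpyrrolidinium triflate (cyclobutaniminium triflate, C9 epimers) | CCCCCCCCC1[C@@H]2C=CCC[C@@H]2C1=[N+]3[C@H](C)CC[C@H]3C.[O-]S(=O)(=O)C(F)(F)F | intermediate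
7 | 8-endo-octyl-cis-bicyclo[4.2.0]oct-2-en-7-one (octyl cis to the six-membered ring) | CCCCCCCC[C@@H]1[C@@H]2C=CCC[C@@H]2C1=O | intermediate
8 | 8-exo-octyl-cis-bicyclo[4.2.0]oct-2-en-7-one (octyl trans to the six-membered ring) | CCCCCCCC[C@H]1[C@@H]2C=CCC[C@@H]2C1=O | intermediate
9 | triethyl phosphonoacetate | CCOC(=O)CP(=O)(OCC)OCC | starting material
10 | ethyl 2-(8-exo-octyl-cis-bicyclo[4.2.0]oct-2-en-7-ylidene)acetate (E/Z mixture) | CCCCCCCC[C@H]1[C@@H]2C=CCC[C@@H]2C1=CC(=O)OCC | intermediate
11 | ethyl 2-(8-exo-octyl-cis-bicyclo[4.2.0]oct-2-en-7-endo-yl)acetate | CCCCCCCC[C@H]1[C@@H]2C=CCC[C@@H]2[C@@H]1CC(=O)OCC | intermediate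
12 | ethyl 2-(7-exo-octyl-3-oxo-cis-bicyclo[4.2.0]oct-4-en-8-endo-yl)acetate | CCCCCCCC[C@H]1[C@@H]2C=CC(=O)C[C@@H]2[C@@H]1CC(=O)OCC | intermediate
13 | 8-endo-(2-hydroxyethyl)-7-exo-octyl-cis-bicyclo[4.2.0]oct-4-en-3-ol (carbinol epimers) | CCCCCCCC[C@H]1[C@@H]2C=CC(O)C[C@@H]2[C@@H]1CCO | intermediate
14 | 2-(7-exo-octyl-3-oxo-cis-bicyclo[4.2.0]oct-4-en-8-endo-yl)acetaldehyde | CCCCCCCC[C@H]1[C@@H]2C=CC(=O)C[C@@H]2[C@@H]1CC=O | intermediate
15 | nitromethane | C[N+](=O)[O-] | starting material
16 | 8-endo-(2-hydroxy-3-nitropropyl)-7-exo-octyl-cis-bicyclo[4.2.0]oct-4-en-3-one (carbinol epimers) | CCCCCCCC[C@H]1[C@@H]2C=CC(=O)C[C@@H]2[C@@H]1CC(O)C[N+](=O)[O-] | intermediate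
17 | 1-nitro-3-(7-exo-octyl-3-oxo-cis-bicyclo[4.2.0]oct-4-en-8-endo-yl)propan-2-yl methanesulfonate | CCCCCCCC[C@H]1[C@@H]2C=CC(=O)C[C@@H]2[C@@H]1CC(OS(C)(=O)=O)C[N+](=O)[O-] | intermediate
18 | 8-endo-[(E)-3-nitroprop-2-en-1-yl]-7-exo-octyl-cis-bicyclo[4.2.0]oct-4-en-3-one (key-step precursor) | CCCCCCCC[C@H]1[C@@H]2C=CC(=O)C[C@@H]2[C@@H]1C/C=C/[N+](=O)[O-] | intermediate
19 | 8-endo-[(E)-3-nitroprop-2-en-1-yl]-7-exo-octyl-3-(trimethylsilyloxy)-cis-bicyclo[4.2.0]octa-2,4-diene (silyl dienol ether) | CCCCCCCC[C@H]1[C@@H]2C=CC(O[Si](C)(C)C)=C[C@@H]2[C@@H]1C/C=C/[N+](=O)[O-] | intermediate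
20 | trimethylsilyl nitronate of 21 (ring C closed, C17H=N(O)OSiMe3) | CCCCCCCC[C@H]1[C@@H]2C=CC(=O)[C@@H]3[C@@H](C=[N+]([O-])O[Si](C)(C)C)C[C@H]1[C@H]23 | intermediate
21 | tricyclic nitro enone: cyclobutane, ring A enone and ring C; C18 nitromethyl trans to C13 on ring C; H21/H22 cis (key-step product) | CCCCCCCC[C@H]1[C@@H]2C=CC(=O)[C@@H]3[C@@H](C[N+](=O)[O-])C[C@H]1[C@H]23 | intermediate
22 | ethyl 2-(diethoxyphosphoryl)acrylate | CCOC(=O)C(=C)P(=O)(OCC)OCC | starting material
23 | phosphonate Michael adduct of 21 (C17 nitro, C16H2, C14H(PO(OEt)2)CO2Et) | CCCCCCCC[C@H]1[C@@H]2C=CC(=O)[C@@H]3[C@@H](C(CC(C(=O)OCC)P(=O)(OCC)OCC)[N+](=O)[O-])C[C@H]1[C@H]23 | intermediate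
24 | tetracyclic nitro dienoate: ring B closed, C13=C14(CO2Et), C17 nitro (epimers), B/C trans-fused | CCCCCCCC[C@H]1[C@@H]2C=CC3=C(C(=O)OCC)CC([N+](=O)[O-])[C@H]4C[C@H]1[C@H]2[C@@H]43 | intermediate
25 | sodium C17 nitronate of 24 | CCCCCCCC[C@H]1[C@@H]2C=CC3=C(C(=O)OCC)CC(=[N+]([O-])[O-])[C@H]4C[C@H]1[C@H]2[C@@H]43.[Na+] | intermediate
26 | tetracyclic C17 ketone with C13=C14(CO2Et) (β,γ-unsaturated ketone) | CCCCCCCC[C@H]1[C@@H]2C=CC3=C(C(=O)OCC)CC(=O)[C@H]4C[C@H]1[C@H]2[C@@H]43 | intermediate
27 | C13 hydroperoxide: C13–OOH cis to H22, C14=C16, C17=O, ethyl ester | CCCCCCCC[C@H]1[C@@H]2C=C[C@]3(OO)C(C(=O)OCC)=CC(=O)[C@H]4C[C@H]1[C@H]2[C@@H]43 | intermediate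
28 | C13-hydroxy ene-keto ester: C13–OH cis to H22, C14=C16, C17=O | CCCCCCCC[C@H]1[C@@H]2C=C[C@]3(O)C(C(=O)OCC)=CC(=O)[C@H]4C[C@H]1[C@H]2[C@@H]43 | intermediate
29 | C17-epi diol ethyl ester (C17–OH trans to C13–OH) | CCCCCCCC[C@H]1[C@@H]2C=C[C@]3(O)C(C(=O)OCC)=C[C@H](O)[C@H]4C[C@H]1[C@H]2[C@@H]43 | intermediate
30 | C17 4-nitrobenzoate ethyl ester (C17–O cis to C13–OH) | CCCCCCCC[C@H]1[C@@H]2C=C[C@]3(O)C(C(=O)OCC)=C[C@@H](OC(=O)c5ccc(cc5)[N+](=O)[O-])[C@H]4C[C@H]1[C@H]2[C@@H]43 | intermediate
31 | CNP0106718.3 (target acid) | CCCCCCCC[C@H]1[C@@H]2C=C[C@]3(O)C(C(=O)O)=C[C@@H](O)[C@H]4C[C@H]1[C@H]2[C@@H]43 | target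

**Step count and risks**

Total step count: 16. Longest linear sequence: 16 steps (1 to 31); all other starting materials enter as purchased reagents.

Steps most likely to fail:

1. Step 10 (key step). The nitroalkene may be lost to amine-induced deconjugation to the allylic nitro isomer, or to oligomerisation, before the enol silane engages it. In that case the acceptor is kept masked. Nitro alcohol 16 is acetylated (Ac2O, DMAP cat., CH2Cl2, 0 °C) to the β-nitro acetate F1. LiN(SiMe3)2 (2.05 equiv, THF, −78 °C) then forms the C22 lithium enolate and the C17 nitronate together, as the dilithium enolate–nitronate F2. On warming to −20 °C the nitronate expels acetate, so the nitroalkene appears only next to the preformed enolate and with no free base present; the enolate closes ring C, and an AcOH quench returns to the route at 21.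

2. Step 13. The ene reaction may show poor site selectivity (removal of H22 instead of a C16 hydrogen) or slow uptake by the electron-poor alkene. Oxygen is then brought in through the enolate instead. From 26, KOtBu (1.1 equiv, THF/t-BuOH, −40 °C) removes the doubly activated C16 proton to give the potassium dienolate F3. This is oxygenated at its γ-terminus C13 with O2 in the presence of P(OEt)3, the known γ-autoxidation of β,γ-unsaturated ketones, on the same H22 face. It passes through hydroperoxide 27 and rejoins the route at 28.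

3. Step 5. Oxygenation may not be selective for C13, through capture of the allyl radical at its cyclobutane-flanked terminus C11 or hydrogen abstraction at the C10 bridgehead. The radical chain is then replaced by a closed-shell sequence. From 11, SeO2 (0.5 equiv) with t-BuOOH in CH2Cl2 gives, by ene reaction and [2,3]-shift, the C13 allylic alcohol F4 with the double bond left at C11=C12 (the methylene is attacked in preference to the methine). MnO2 in CH2Cl2 then oxidises F4 to 12.

**Further compounds**

F1 | step 10 | 1-nitro-3-(7-exo-octyl-3-oxo-cis-bicyclo[4.2.0]oct-4-en-8-endo-yl)propan-2-yl acetate | CCCCCCCC[C@H]1[C@@H]2C=CC(=O)C[C@@H]2[C@@H]1CC(OC(C)=O)C[N+](=O)[O-]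
F2 | step 10 | dilithium C22 enolate–C17 nitronate of F1 | CCCCCCCC[C@H]1[C@@H]2C=CC([O-])=C[C@@H]2[C@@H]1CC(OC(C)=O)C=[N+]([O-])[O-].[Li+].[Li+]
F3 | step 13 | potassium C17 dienolate of 26 (C16=C17–O−, C13=C14) | CCCCCCCC[C@H]1[C@@H]2C=CC3=C(C(=O)OCC)C=C([O-])[C@H]4C[C@H]1[C@H]2[C@@H]43.[K+]
F4 | step 5 | ethyl 2-(3-hydroxy-7-exo-octyl-cis-bicyclo[4.2.0]oct-4-en-8-endo-yl)acetate (carbinol epimers) | CCCCCCCC[C@H]1[C@@H]2C=CC(O)C[C@@H]2[C@@H]1CC(=O)OCC
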